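The numbers in the tables were computed with constants of no real substance; scatter was added.

- A closed, stirred vessel of constant volume holds starting material that may leave by reversible routes to target, isomer of the product and third isomer, while target may also bind starting material into the idle adduct. Amounts here are fractions of the charge, with the adduct counted in target.

| flask | starting material | remark | time |
|---|---|---|---|
| north | 0.10 M | run made earlier |  |
| west | 0.15 M | run made earlier |  |
| alder | 0.20 M |  | 8.0 h |
| cedar | 0.20 M |  | 15 h |

| run | time / h | starting material / % | third isomer / % | target / % | isomer of the product / % |
|---|---|---|---|---|---|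
| north | 0.833 | 70.7 | 10.4 | 8.9 | 4.3 |
| north | 1.33 | 59.5 | 16.4 | 15.4 | 5.3 |
| north | 2.00 | 46.6 | 21.9 | 21.2 | 6.9 |
| north | 4.00 | 25.8 | 28.0 | 30.8 | 8.8 |
| north | 6.00 | 16.7 | 30.4 | 37.5 | 13.9 |
| north | 10.0 | 12.7 | 31.0 | 41.5 | 14.2 |
| west | 1.50 | 54.9 | 16.9 | 15.2 | 4.6 |
| west | 3.00 | 33.5 | 25.4 | 26.6 | 9.5 |
| west | 5.00 | 19.0 | 29.1 | 32.9 | 11.3 |
| west | 6.00 | 17.0 | 27.8 | 34.5 | 11.7 |
| west | 8.00 | 14.3 | 31.0 | 37.8 | 12.9 |
| west | 10.0 | 10.0 | 32.8 | 40.0 | 13.4 |

(scatter of a reading: 1 percentage point)

- in percentages every species weighs as the starting material in it: one idle adduct counts as two
- for target the idle adduct is counted in
- what may be going on: starting material <-> target; starting material <-> isomer of the product; starting material <-> third isomer; starting material + target <-> idle adduct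
- in an amount of target, one idle adduct counts as one target

1. which of these there is most of at the end, counted by the starting material in it, alder (target / isomer of the product / starting material / third isomer)
2. which of these there is most of at the end, counted by the starting material in it, cedar (target / isomer of the product / starting material / third isomer)
3. how much there is at the end of the one of these that leads, in percent of the starting material charged: alder
4. how much there is at the end of the one of these that leads, in percent of the starting material charged: cedar

- Divide target's gain by starting material's loss and time drops out. The bench rule, kinetic control, says this split stays fixed, so target over the charge converted is a constant. West at 3.00 h reads 0.400. Applied to west at 8.00 h, with 14.3% left, the rule gives 34.3%, but the reading is 37.8%.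
- That is the border of the rule. West's share at 8.00 h is 0.441, higher by a factor of 1.10. Meanwhile north's third isomer goes from 30.4% at 6.00 h to 31.0% at 10.0 h, a step within the scatter of 1 percentage point.
- So you should carry the drift too. Between those two readings west's share climbs 0.00821 /h, and continuing that line gives my estimate, the projected target share at the later time, target over charge converted at 15 h: 0.499.
- My reckoning crosses charges: north and west differ by 1.5 points in target at their last readings. For alder I take west's 37.8% of target against 31.0% of third isomer, so I expect target to lead. For cedar, the projected share on west's last 10.0% left gives 44.9%, so I expect target to lead there too, over west's last 32.8% of third isomer.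
- The forecast names target for alder at 39% and target for cedar at 45%, on the ground that “Target therefore leads at late times”.
- The flasks give target at 38.3% in alder and target at 44.5% in cedar. Left for 150 h, cedar stands at 59.6% of target. With cedar's own 8.7% of starting material left, the projected share gives 45.6%, against the computed 44.5%.

    starting material ⇌ target (K = 8.70, k = 4.21 × 10⁻⁵ /s)
    starting material ⇌ isomer of the product (K = 2.30, k = 1.58 × 10⁻⁵ /s)
    starting material ⇌ third isomer (K = 2.30, k = 4.42 × 10⁻⁵ /s)
    starting material + target ⇌ idle adduct, settled at all times (K = 6.20 /M)

- A neighbouring flask is like cedar but charged at 0.080 M. With its 9.0% of starting material left, the projected share gives 45.4% of target, and the computed neighbouring flask holds 45.3%.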